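Start with the cycle.

starting material 0.32 M; coupling partner 0.160 M; protic impurity 0.0960 M; free catalyst 8.0 mM

    catalyst intermediate B → free catalyst + product (k1 = 2.5 s⁻¹)
    starting material + free catalyst → catalyst intermediate A (k2 = 0.16 M⁻¹ s⁻¹)
    starting material + protic impurity → quenched substrate (k3 = 0.0029 M⁻¹ s⁻¹)
    coupling partner + catalyst intermediate A ⇌ catalyst intermediate B (K4 = 2.3 M⁻¹, k4 = 0.74 M⁻¹ s⁻¹)

* apparent order in free catalyst when 30% of the starting material are converted (percent change of the rate of making product for one percent more free catalyst charged)

Take the catalytic cycle by itself, with the flask's fractions held fixed. Every form of the catalyst scales with the charge, so the rate of making product is the catalyst charged times a turnover rate, and the order is 1. Catalyst intermediate B goes on to product faster than it falls back, with 0.886 of it going forward.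

Now let the cycle consume coupling partner. If the cycle is the one consumer, and leaving aside what sits on the catalyst, the partner used at a given conversion follows from that conversion, so the order stays 1.

Now add the quench. With all the catalyst free, the selectivity factor at the start is 4.60. I take the free fraction of the catalyst at the charge, 0.672, and hold the protic impurity at its charge. That gives 3.09, so a fraction 0.755 of the converted starting material passes through the catalyst. At the conversion asked about, the coupling partner left is then 0.547 of its charge.

The waiting share is the fraction of the catalyst sitting as catalyst intermediate A, waiting for coupling partner: 0.385. In my reckoning the order of the rate in coupling partner equals this share, and one percent more catalyst lowers the partner left by 0.203 percent, so my order is 0.922.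

The forecast gave 0.93, on this ground: “More catalyst also wins a larger share of the starting material from the quench”.

The simulation gives 0.94. Until 0.391 h, when coupling partner fell below 2 percent of its charge, the cycle turned. Catalyst intermediate A held 37.5% of the catalyst at 0.0921 h, against a waiting share of 0.385, and 43.1% at 0.150 h, against 0.439 from that moment's fractions. Afterwards, with catalyst intermediate A at >99.9% of the catalyst by 0.750 h, product stood at 50.0% of the starting material charged, while starting material and protic impurity went on reacting, taking quenched substrate from 19.8% to 30.0% by 15.0 h.

(The numbers are those of an exercise; no experiment stands behind them.)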